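**Retrosynthetic overview**
- The C8' methyl ketone is unmasked last from a terminal alkene (Wacker oxidation).
- C6–C1' bond: a tertiary peroxycarbenium ion at C6 is alkylated by a ketone homoenolate equivalent (siloxycyclopropane); this sets C6 by 1,4-induction from C3.
- C3–C2 bond: catalytic asymmetric Mukaiyama addition of a propanoate silyl ketene acetal to the C3 peroxycarbenium ion; this sets C3 and C2.
- The 1,2-dioxane (the only ring, formed first) comes from aerobic cobalt-catalysed ring expansion of a 2-acetoxy-1-methylcyclobutanol: O2 is inserted into the C1–C2 bond, leaving an acetate at C3 and a hemiketal at C6.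
- Small pieces: 2-hydroxycyclobutanone, methyl propanoate, methyl 2-methylpropanoate, 5-bromopent-1-ene.

Assumption: the enantiomer of the IDPi catalyst that gives the (3S) series is used in step 6, and the four small starting materials are taken as purchased.

Target descriptors derived from the SMILES: C2 = S, C3 = S, C6 = R; the C3 side chain and the long C6 chain are cis on the ring, and C2/C3 are anti.

Step 1
Reactants: 1 2-hydroxycyclobutan-1-one
Product: 2 1-methylcyclobutane-1,2-diol
Conditions: MeMgBr (2.5 equiv), THF, −78 to 0 °C; aq NH4Cl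
Reagents that add atoms: methylmagnesium bromide C[Mg]Br
Why: Grignard addition, in which the first equivalent deprotonates the hydroxyl and the second adds to the strained ketone; the cis/trans ratio is irrelevant because both carbinol carbons become acetal-type centres in step 3.

Step 2
Reactants: 2 1-methylcyclobutane-1,2-diol
Product: 3 2-hydroxy-2-methylcyclobutyl acetate
Conditions: Ac2O (1.05 equiv), pyridine, DMAP (5 mol %), CH2Cl2, 0 °C
Reagents that add atoms: acetic anhydride CC(=O)OC(C)=O
Why: DMAP-catalysed acylation is selective for the secondary over the tertiary hydroxyl, which leaves the tertiary alcohol free for alkoxy-radical generation.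

Step 3
Reactants: 3 2-hydroxy-2-methylcyclobutyl acetate
Product: 5 (6-hydroxy-6-methyl-1,2-dioxan-3-yl) acetate, via 1-hydroperoxy-4-oxopentyl acetate 4 (not isolated)
Conditions: Co(acac)2 (20 mol %), O2 (1 atm), CH2Cl2, 25 °C
Reagents that add atoms: dioxygen O=O
Why: Cobalt-catalysed aerobic oxidative ring expansion of a cyclobutanol, in which the cobalt alkoxide gives the tertiary alkoxy radical, β-scission opens the ring towards the acetoxy-bearing carbon (oxygen-stabilised radical), O2 is captured and hydroperoxide 4 closes on the methyl ketone; both new stereocentres are acetal-type and are ionised later, so no control is needed.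

Step 4
Reactants: 5 (6-hydroxy-6-methyl-1,2-dioxan-3-yl) acetate
Product: 6 (6-{[tert-butyl(dimethyl)silyl]oxy}-6-methyl-1,2-dioxan-3-yl) acetate
Conditions: tBuMe2SiOTf (1.1 equiv), 2,6-lutidine (1.5 equiv), CH2Cl2, −78 °C
Reagents that add atoms: tert-butyldimethylsilyl trifluoromethanesulfonate CC(C)(C)[Si](C)(C)OS(=O)(=O)C(F)(F)F
Why: O-silylation of the tertiary peroxy-hemiketal hydroxyl (the cyclic tautomer reacts, as in acylations of dioxanols) turns C6 into a hindered silyl ketal that should ionise far less readily than the C3 acetate and locks the ring against ring–chain tautomerism.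

Step 5
Reactants: 7 methyl propanoate
Product: 9 (E)-1-methoxy-1-(trimethylsilyloxy)prop-1-ene, via lithium enolate of methyl propanoate 8 (not isolated)
Conditions: LiN(iPr)2 (1.05 equiv), THF, −78 °C; Me3SiCl (1.2 equiv), −78 °C to rt; distil
Reagents that add atoms: chlorotrimethylsilane C[Si](C)(C)Cl
Why: Kinetic enolisation under Ireland conditions (THF, no HMPA) followed by O-silylation gives the (E)-silyl ketene acetal (CH3 trans to OSiMe3) in about 9:1 geometric purity.

Step 6
Reactants: 6 (6-{[tert-butyl(dimethyl)silyl]oxy}-6-methyl-1,2-dioxan-3-yl) acetate; 9 (E)-1-methoxy-1-(trimethylsilyloxy)prop-1-ene (2.0 equiv)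
Product: 10 methyl (2S)-2-[(3S)-6-{[tert-butyl(dimethyl)silyl]oxy}-6-methyl-1,2-dioxan-3-yl]propanoate (both C6 epimers)
Conditions: IDPi A (3 mol %, its enantiomer chosen for the (3S) product; imidodiphosphorimidate HN[P(=NSO2CF3)(O,O'-3,3'-Ar2-1,1'-binaphthalene-2,2'-diyl)]2, Ar = 3,5-(CF3)2C6H3), toluene, −78 °C
Reagents that add atoms: none
Why: Proposed new method: asymmetric counteranion-directed silylium catalysis on a cyclic peroxycarbenium ion, in which the silylated IDPi ionises the C3 acetate (Me3SiOAc leaves), the O–O–CH+ cation is held in the confined chiral anion, and the (E)-ketene acetal adds through an open antiperiplanar transition state, so that C3 (S) is set by catalyst-controlled face selection and C2 (S, anti) by relative topicity, while both C6 ketal epimers converge because C6 is re-ionised in step 9; the closest known reactions are IDPi-catalysed Mukaiyama additions to cyclic aliphatic oxocarbenium ions from lactol acetates and achiral Lewis-acid Mukaiyama additions to 3-acetoxy-1,2-dioxanes.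

Step 7
Reactants: 11 methyl 2-methylpropanoate; 12 5-bromopent-1-ene
Product: 14 methyl 2,2-dimethylhept-6-enoate, via lithium enolate of methyl 2-methylpropanoate 13 (not isolated)
Conditions: LiN(iPr)2 (1.1 equiv), THF, −78 °C; then 12 (1.1 equiv), DMPU, −78 °C to rt
Reagents that add atoms: none
Why: SN2 alkylation of the lithium ester enolate by the primary bromide builds the gem-dimethyl quaternary carbon; no stereocentre is involved.

Step 8
Reactants: 14 methyl 2,2-dimethylhept-6-enoate
Product: 15 1-(2-methylhept-6-en-2-yl)cyclopropan-1-ol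
Conditions: EtMgBr (3.0 equiv), Ti(OiPr)4 (20 mol %), Et2O/THF, 0 °C to rt; aq NH4Cl
Reagents that add atoms: ethylmagnesium bromide CC[Mg]Br
Why: Kulinkovich cyclopropanation, in which the titanacyclopropane formed from EtMgBr and Ti(OiPr)4 acts as a 1,2-dicarbanion towards the ester; the remote terminal alkene does not exchange under EtMgBr conditions.

Step 9
Reactants: 10 methyl (2S)-2-[(3S)-6-{[tert-butyl(dimethyl)silyl]oxy}-6-methyl-1,2-dioxan-3-yl]propanoate; 15 1-(2-methylhept-6-en-2-yl)cyclopropan-1-ol (1.5 equiv)
Product: 17 methyl (2S)-2-[(3S,6R)-6-(4,4-dimethyl-3-oxonon-8-en-1-yl)-6-methyl-1,2-dioxan-3-yl]propanoate, via 1-(2-methylhept-6-en-2-yl)cyclopropyl trimethylsilyl ether 16 (not isolated)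
Conditions: 15, Me3SiOTf (1.8 equiv), 2,6-lutidine (1.6 equiv), CH2Cl2, −78 °C, 30 min; then 10, −78 to −30 °C
Reagents that add atoms: none
Why: Proposed new method: homo-Mukaiyama alkylation, in which excess Me3SiOTf ionises the tertiary silyl peroxyketal to the C6 peroxycarbenium ion, this attacks a ring CH2 of siloxycyclopropane 16 (σ-bond raised by the siloxy donor) with C–C cleavage to a silyloxocarbenium ion that loses Me3Si to give the ketone, and axial attack on the half-chair with the C3 side chain pseudo-equatorial puts the new chain axial and cis to the C3 substituent with CH3 equatorial, i.e. (6R), leaving C2 and C3 untouched; the closest known reactions are Sakurai and Mukaiyama additions to peroxycarbenium ions of 1,2-dioxanes (3,6-cis selective) and electrophilic ring opening of siloxycyclopropanes as ketone homoenolate equivalents.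

Step 10
Reactants: 17 methyl (2S)-2-[(3S,6R)-6-(4,4-dimethyl-3-oxonon-8-en-1-yl)-6-methyl-1,2-dioxan-3-yl]propanoate
Product: 18 methyl (2S)-2-[(3S,6R)-6-(4,4-dimethyl-3,8-dioxononyl)-6-methyl-1,2-dioxan-3-yl]propanoate (diacarperoxide B)
Conditions: PdCl2(Quinox) (5 mol %; Quinox = 2-(4,5-dihydro-1,3-oxazol-2-yl)quinoline), AgSbF6 (12 mol %), aq tBuOOH (70 %, 12 equiv), CH2Cl2, 0 °C to rt
Reagents that add atoms: tert-butyl hydroperoxide CC(C)(C)OO
Why: Peroxide-mediated Wacker–Tsuji oxidation gives the methyl ketone with Markovnikov selectivity under copper-free conditions that leave the ring peroxide, the ester and the three stereocentres untouched.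

**Compound list**
1 | 2-hydroxycyclobutan-1-one | O=C1CCC1O | starting material
2 | 1-methylcyclobutane-1,2-diol (racemic, cis/trans mixture) | CC1(O)CCC1O | intermediate
3 | 2-hydroxy-2-methylcyclobutyl acetate (racemic, cis/trans mixture) | CC(=O)OC1CCC1(C)O | intermediate
4 | 1-hydroperoxy-4-oxopentyl acetate | CC(=O)CCC(OO)OC(C)=O | intermediate
5 | (6-hydroxy-6-methyl-1,2-dioxan-3-yl) acetate (racemic, diastereomer mixture) | CC(=O)OC1CCC(C)(O)OO1 | intermediate
6 | (6-{[tert-butyl(dimethyl)silyl]oxy}-6-methyl-1,2-dioxan-3-yl) acetate (racemic, diastereomer mixture) | CC(=O)OC1CCC(C)(O[Si](C)(C)C(C)(C)C)OO1 | intermediate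
7 | methyl propanoate | CCC(=O)OC | starting material
8 | lithium enolate of methyl propanoate (CH3 trans to OLi) | C/C=C(/O[Li])OC | intermediate
9 | (E)-1-methoxy-1-(trimethylsilyloxy)prop-1-ene | C/C=C(/O[Si](C)(C)C)OC | intermediate
10 | methyl (2S)-2-[(3S)-6-{[tert-butyl(dimethyl)silyl]oxy}-6-methyl-1,2-dioxan-3-yl]propanoate (both C6 epimers) | COC(=O)[C@@H](C)[C@@H]1CCC(C)(O[Si](C)(C)C(C)(C)C)OO1 | intermediate
11 | methyl 2-methylpropanoate | COC(=O)C(C)C | starting material
12 | 5-bromopent-1-ene | C=CCCCBr | starting material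
13 | lithium enolate of methyl 2-methylpropanoate | CC(C)=C(O[Li])OC | intermediate
14 | methyl 2,2-dimethylhept-6-enoate | COC(=O)C(C)(C)CCCC=C | intermediate
15 | 1-(2-methylhept-6-en-2-yl)cyclopropan-1-ol | OC1(CC1)C(C)(C)CCCC=C | intermediate
16 | 1-(2-methylhept-6-en-2-yl)cyclopropyl trimethylsilyl ether | C[Si](C)(C)OC1(CC1)C(C)(C)CCCC=C | intermediate
17 | methyl (2S)-2-[(3S,6R)-6-(4,4-dimethyl-3-oxonon-8-en-1-yl)-6-methyl-1,2-dioxan-3-yl]propanoate | COC(=O)[C@@H](C)[C@@H]1CC[C@](C)(CCC(=O)C(C)(C)CCCC=C)OO1 | intermediate
18 | methyl (2S)-2-[(3S,6R)-6-(4,4-dimethyl-3,8-dioxononyl)-6-methyl-1,2-dioxan-3-yl]propanoate (diacarperoxide B) | COC(=O)[C@@H](C)[C@@H]1CC[C@](C)(CCC(=O)C(C)(C)CCCC(C)=O)OO1 | target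

**Totals**
Total step count: 10. Longest linear sequence: 7 (steps 1, 2, 3, 4, 6, 9, 10).

**Three steps most likely to fail**

Step 6 (proposed new step). The risks are competitive ionisation of the C6 silyl ketal, a mismatched C6 epimer that reacts more slowly or less selectively, and an unproven anti/syn ratio at C2. The fallback sets out from 6 (with 9) and comes back at 10. Sc(OTf)3 (10 mol %) in CH2Cl2 at −40 °C, the established achiral Lewis-acid Mukaiyama reaction of 3-acetoxy-1,2-dioxanes, gives methyl 2-(6-{[tert-butyl(dimethyl)silyl]oxy}-6-methyl-1,2-dioxan-3-yl)propanoate as the mixture of stereoisomers F3. Preparative HPLC on a chiral stationary phase then isolates the (2S,3S) isomers, which are 10. This replaces asymmetric catalysis by a racemic synthesis followed by resolution.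

Step 9 (proposed new step). The siloxycyclopropane may be too weak a nucleophile, or the tertiary peroxycarbenium ion may fragment before it is trapped. The fallback sets out from 15 and comes back at 17; it puts the chain on C6 before the peroxide is made and gives up control of C6.
- Pd(OAc)2, pyridine and O2 open cyclopropanol 15 oxidatively to 4,4-dimethylnona-1,8-dien-3-one F4.
- DBU-mediated Michael addition of 2-methylcyclobutan-1-one F5 at its substituted α-carbon gives 2-(4,4-dimethyl-3-oxonon-8-en-1-yl)-2-methylcyclobutan-1-one F6.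
- NaBH4 at −78 °C reduces only the strained ring ketone to 1-(2-hydroxy-1-methylcyclobutyl)-4,4-dimethylnon-8-en-3-one F7.
- Co(acac)2 and O2, now through a tertiary alkyl radical, expand the ring to 1-(6-hydroxy-3-methyl-1,2-dioxan-3-yl)-4,4-dimethylnon-8-en-3-one F8.
- Ac2O and pyridine give [6-(4,4-dimethyl-3-oxonon-8-en-1-yl)-6-methyl-1,2-dioxan-3-yl] acetate F9.
- Sc(OTf)3-catalysed Mukaiyama addition of 9, followed by HPLC separation of the stereoisomers on a chiral phase, gives 17.

Step 3. The open-chain α-acetoxy hydroperoxide 4 may lose peracetic acid by acyl shift before it closes, and β-scission towards an acyloxy-bearing carbon is an extension of the usual alkyl- or aryl-substituted cases. The fallback sets out from 2 and comes back at 5. NaIO4 in aqueous THF cleaves diol 2 to 4-oxopentanal F1. H2O2 (50 %) in Et2O adds across both carbonyl groups to give 3-methyl-1,2-dioxane-3,6-diol F2. Ac2O and pyridine at 0 °C then acetylate only the secondary hemiacetal hydroxyl and give 5. This replaces the radical O2 insertion by a polar peroxyacetalisation.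

Further compounds
F1 | step 3 | 4-oxopentanal | CC(=O)CCC=O
F2 | step 3 | 3-methyl-1,2-dioxane-3,6-diol | CC1(O)CCC(O)OO1
F3 | step 6 | methyl 2-(6-{[tert-butyl(dimethyl)silyl]oxy}-6-methyl-1,2-dioxan-3-yl)propanoate (all stereoisomers) | COC(=O)C(C)C1CCC(C)(O[Si](C)(C)C(C)(C)C)OO1
F4 | step 9 | 4,4-dimethylnona-1,8-dien-3-one | C=CC(=O)C(C)(C)CCCC=C
F5 | step 9 | 2-methylcyclobutan-1-one | CC1CCC1=O
F6 | step 9 | 2-(4,4-dimethyl-3-oxonon-8-en-1-yl)-2-methylcyclobutan-1-one | CC1(CCC(=O)C(C)(C)CCCC=C)CCC1=O
F7 | step 9 | 1-(2-hydroxy-1-methylcyclobutyl)-4,4-dimethylnon-8-en-3-one | CC1(CCC(=O)C(C)(C)CCCC=C)CCC1O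
F8 | step 9 | 1-(6-hydroxy-3-methyl-1,2-dioxan-3-yl)-4,4-dimethylnon-8-en-3-one | CC1(CCC(=O)C(C)(C)CCCC=C)CCC(O)OO1
F9 | step 9 | [6-(4,4-dimethyl-3-oxonon-8-en-1-yl)-6-methyl-1,2-dioxan-3-yl] acetate | CC(=O)OC1CCC(C)(CCC(=O)C(C)(C)CCCC=C)OO1
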